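**Strategy.** Ring A is disconnected at C3a–C4 and C7–C7a. The feature exploited is that O1, C7a and C3a of the dihydrofuran ring are the ring oxygen, carbonyl carbon and α-carbon of a trans-γ-aryl-β-(silyloxymethyl)butyrolactone, so C2 and C3 can be set by an Evans aldol before ring A exists. The silyl ketene acetal of that lactone and methyl 3-bromocoumalate then undergo an inverse-demand Diels–Alder reaction; extrusion of CO2 and base-induced loss of silanol deliver ring A (C4–C7 from the pyrone) in one operation, with bromine at C7 as placeholder for methoxy and the C5 ester as precursor of the enal.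

Key step: step 8

Remark: ring positions are given in benzofuran numbering throughout; the transient stereocentres of the non-isolated intermediates 12, 14 and 15 are mixtures and are left undefined in their SMILES.

Step 1
Reactants: 1 (4R)-4-benzyl-1,3-oxazolidin-2-one; 2 methyl 4-chloro-4-oxobutanoate
Product: 3 methyl 4-[(4R)-4-benzyl-2-oxo-1,3-oxazolidin-3-yl]-4-oxobutanoate
Conditions: n-BuLi, THF, −78 °C; then 2, −78 → 0 °C
Reagents that add atoms: none
Why: N-acylation of the lithiated oxazolidinone by the acid chloride (nucleophilic acyl substitution) is the standard entry to Evans imides, and the methyl ester is not attacked at low temperature.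

Step 2
Reactants: 3 methyl 4-[(4R)-4-benzyl-2-oxo-1,3-oxazolidin-3-yl]-4-oxobutanoate; 4 3,4-dimethoxybenzaldehyde
Product: 6 (4R)-4-benzyl-3-{[(2R,3R)-2-(3,4-dimethoxyphenyl)-5-oxooxolan-3-yl]carbonyl}-1,3-oxazolidin-2-one, via syn-aldol hydroxy ester 5 (not isolated)
Conditions: Bu2BOTf, i-Pr2NEt, CH2Cl2, 0 °C; 4, −78 → 0 °C; MeOH, pH 7 buffer, H2O2, 0 °C; then PPTS (cat.), CH2Cl2, 25 °C
Reagents that add atoms: none
Why: Evans syn-aldol reaction, in which the Z-dibutylboron enolate of the imide (the remote ester is not enolised) reacts through a Zimmerman–Traxler chair on the enolate face anti to the benzyl group of the (R)-auxiliary, setting both new centres as R,R; the new hydroxyl then closes onto the methyl ester (5-exo-trig lactonisation), and the syn-aldol geometry places aryl and acyl groups trans on the lactone.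

Step 3
Reactants: 6 (4R)-4-benzyl-3-{[(2R,3R)-2-(3,4-dimethoxyphenyl)-5-oxooxolan-3-yl]carbonyl}-1,3-oxazolidin-2-one
Product: 7 (2R,3R)-2-(3,4-dimethoxyphenyl)-5-oxooxolane-3-carboxylic acid
Conditions: LiOH, H2O2, THF/H2O, 0 °C; Na2SO3; then 1 M HCl to pH 2
Reagents that add atoms: hydrogen peroxide (as LiOOH), OO
Why: Hydroperoxide attacks the exocyclic imide carbonyl selectively (Evans auxiliary cleavage), sulfite reduces the peracid, and acidification re-closes any γ-lactone opened by hydroxide, so both stereocentres should be retained.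

Step 4
Reactants: 7 (2R,3R)-2-(3,4-dimethoxyphenyl)-5-oxooxolane-3-carboxylic acid
Product: 8 (4S,5R)-5-(3,4-dimethoxyphenyl)-4-(hydroxymethyl)oxolan-2-one
Conditions: BH3·SMe2, THF, 0 → 25 °C; MeOH quench
Reagents that add atoms: none
Why: Borane reduces a free carboxylic acid through its acyloxyborane much faster than a lactone, a chemoselective reduction that is routine for paraconic acids and touches no stereocentre (the descriptor at C4 changes only through priority rules).

Step 5
Reactants: 8 (4S,5R)-5-(3,4-dimethoxyphenyl)-4-(hydroxymethyl)oxolan-2-one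
Product: 9 (4S,5R)-4-{[(tert-butyldimethylsilyl)oxy]methyl}-5-(3,4-dimethoxyphenyl)oxolan-2-one
Conditions: TBSCl, imidazole, DMF, 25 °C
Reagents that add atoms: tert-butyldimethylsilyl chloride, CC(C)(C)[Si](C)(C)Cl
Why: Imidazole-promoted silylation of a primary alcohol under near-neutral conditions; masking the hydroxyl before any strong base is used prevents alkoxide-driven translactonisation to the isomeric lactone.

Step 6
Reactants: 9 (4S,5R)-4-{[(tert-butyldimethylsilyl)oxy]methyl}-5-(3,4-dimethoxyphenyl)oxolan-2-one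
Product: 10 (2R,3S)-5-[(tert-butyldimethylsilyl)oxy]-3-{[(tert-butyldimethylsilyl)oxy]methyl}-2-(3,4-dimethoxyphenyl)-2,3-dihydrofuran
Conditions: LDA, THF, −78 °C; TBSCl, DMPU, −78 → 0 °C; pentane, filtration
Reagents that add atoms: tert-butyldimethylsilyl chloride, CC(C)(C)[Si](C)(C)Cl
Why: Kinetic deprotonation of the lactone α-CH2 and O-silylation of the lithium enolate in THF/DMPU (enolate trapping as used for Ireland–Claisen substrates) should give the cyclic silyl ketene acetal; the tert-butyldimethylsilyl group is chosen because it silylates only on oxygen, survives handling and resists silyl transfer in step 8, and neither stereocentre bears an acidic hydrogen.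

Step 7
Reactants: 11 methyl 2-oxo-2H-pyran-5-carboxylate (methyl coumalate)
Product: 13 methyl 3-bromo-2-oxo-2H-pyran-5-carboxylate, via 3,6-dibromide 12 (not isolated)
Conditions: Br2, CH2Cl2, 25 °C; then Et3N, 0 °C
Reagents that add atoms: bromine, BrBr
Why: Electrophilic bromination of a 2-pyrone by addition–elimination: bromine enters at C3, the nucleophilic terminus of the ring-oxygen dienol ether (C5 is blocked by the ester), and triethylamine removes HBr from the adduct to restore the pyrone.

Step 8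
Reactants: 10 (2R,3S)-5-[(tert-butyldimethylsilyl)oxy]-3-{[(tert-butyldimethylsilyl)oxy]methyl}-2-(3,4-dimethoxyphenyl)-2,3-dihydrofuran; 13 methyl 3-bromo-2-oxo-2H-pyran-5-carboxylate
Product: 16 methyl (2R,3S)-7-bromo-3-{[(tert-butyldimethylsilyl)oxy]methyl}-2-(3,4-dimethoxyphenyl)-2,3-dihydro-1-benzofuran-5-carboxylate, via bridged lactone cycloadduct 14 (not isolated), via silyl ketal cyclohexadiene 15 (not isolated)
Conditions: i-Pr2NEt (0.2 equiv), PhMe, 25 → 110 °C; then DBU, 60 °C
Reagents that add atoms: none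
Why: The electron-rich ketene acetal and the electron-poor bromopyrone should combine in an inverse-electron-demand [4+2] cycloaddition (highly asynchronous, C3a–C4 leading), the bridged lactone 14 loses CO2 by retro-[4+2], and DBU removes the C3a hydrogen of diene 15 (vinylogous to the C5 ester) so that silanolate leaves C7a and ring A aromatises (E1cB). The closest known reaction type is the benzannulation of coumalates and 3-halo-2-pyrones with ketene acetals to give para-alkoxybenzoates. Ring A is closed by intermolecular [4+2] cycloaddition, with C4–C7 coming from the pyrone and C3a and C7a from the ketene acetal, while the dihydrofuran ring is carried through intact. No lasting stereocentre is created: C2 and C3 come unchanged from the lactone (C3 has no acidic hydrogen) and the transient centres vanish on aromatisation. The regiochemistry needed is secured by polarisation, since the nucleophilic α-carbon attacks pyrone C6, the terminus activated by both the C5 ester and the ring carbonyl, which puts bromine at C7 and the ester at C5. Loss of the exocyclic silyloxy group in preference to O1 is secured by aromatising under base in an acid-free medium: silanolate is the better leaving group, and in the planar C3a carbanion O1 is held near the ring plane by the five-membered ring whereas the exocyclic C–O bond is aligned with the π system.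

Step 9
Reactants: 16 methyl (2R,3S)-7-bromo-3-{[(tert-butyldimethylsilyl)oxy]methyl}-2-(3,4-dimethoxyphenyl)-2,3-dihydro-1-benzofuran-5-carboxylate
Product: 17 methyl (2R,3S)-3-{[(tert-butyldimethylsilyl)oxy]methyl}-2-(3,4-dimethoxyphenyl)-7-methoxy-2,3-dihydro-1-benzofuran-5-carboxylate
Conditions: Pd2(dba)3 (cat.), tBuBrettPhos, Cs2CO3, MeOH (5 equiv), PhMe, 60 °C
Reagents that add atoms: methanol, CO
Why: Palladium-catalysed C–O cross-coupling of an aryl bromide with methanol (Buchwald–Hartwig etherification), in which the bulky biarylphosphine favours C–O reductive elimination from divalent palladium over β-hydride elimination; carbonate/methanol leaves the methyl ester (degenerate exchange) and the alkyl silyl ether intact.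

Step 10
Reactants: 17 methyl (2R,3S)-3-{[(tert-butyldimethylsilyl)oxy]methyl}-2-(3,4-dimethoxyphenyl)-7-methoxy-2,3-dihydro-1-benzofuran-5-carboxylate
Product: 18 [(2R,3S)-3-{[(tert-butyldimethylsilyl)oxy]methyl}-2-(3,4-dimethoxyphenyl)-7-methoxy-2,3-dihydro-1-benzofuran-5-yl]methanol
Conditions: i-Bu2AlH (DIBAL-H), CH2Cl2, −78 → 0 °C; Rochelle salt work-up
Reagents that add atoms: none
Why: Excess DIBAL-H reduces the aryl methyl ester to the benzylic alcohol (hydride reduction), while aryl ethers and the silyl ether are inert.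

Step 11
Reactants: 18 [(2R,3S)-3-{[(tert-butyldimethylsilyl)oxy]methyl}-2-(3,4-dimethoxyphenyl)-7-methoxy-2,3-dihydro-1-benzofuran-5-yl]methanol
Product: 19 (2R,3S)-3-{[(tert-butyldimethylsilyl)oxy]methyl}-2-(3,4-dimethoxyphenyl)-7-methoxy-2,3-dihydro-1-benzofuran-5-carbaldehyde
Conditions: MnO2 (activated, excess), CH2Cl2, 25 °C
Reagents that add atoms: none
Why: Activated MnO2 oxidises electron-rich benzylic alcohols to aldehydes without over-oxidation and without affecting the benzylic ether positions.

Step 12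
Reactants: 19 (2R,3S)-3-{[(tert-butyldimethylsilyl)oxy]methyl}-2-(3,4-dimethoxyphenyl)-7-methoxy-2,3-dihydro-1-benzofuran-5-carbaldehyde
Product: 20 (2E)-3-[(2R,3S)-3-{[(tert-butyldimethylsilyl)oxy]methyl}-2-(3,4-dimethoxyphenyl)-7-methoxy-2,3-dihydro-1-benzofuran-5-yl]prop-2-enal
Conditions: Ph3P=CHCHO (1.1 equiv), PhMe, 80 °C
Reagents that add atoms: (triphenylphosphoranylidene)acetaldehyde, O=CC=P(c1ccccc1)(c1ccccc1)c1ccccc1
Why: Wittig olefination with the stabilised formylmethylene ylide should give the E-enal selectively, and a near-stoichiometric amount of ylide limits further homologation.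

Step 13
Reactants: 20 (2E)-3-[(2R,3S)-3-{[(tert-butyldimethylsilyl)oxy]methyl}-2-(3,4-dimethoxyphenyl)-7-methoxy-2,3-dihydro-1-benzofuran-5-yl]prop-2-enal
Product: 21 4-O-methylbalanophonin, (2E)-3-[(2R,3S)-2-(3,4-dimethoxyphenyl)-3-(hydroxymethyl)-7-methoxy-2,3-dihydro-1-benzofuran-5-yl]prop-2-enal
Conditions: HF·pyridine, pyridine, THF, 0 → 25 °C
Reagents that add atoms: none
Why: Buffered fluoride-mediated desilylation cleaves the primary silyl ether without conjugate addition to the enal or ionisation of the benzylic C2–O bond, so neither stereocentre nor the alkene geometry is affected.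

**Compound list**

1 | (4R)-4-benzyl-1,3-oxazolidin-2-one | O=C1N[C@H](Cc2ccccc2)CO1 | starting material
2 | methyl 4-chloro-4-oxobutanoate | COC(=O)CCC(Cl)=O | starting material
3 | methyl 4-[(4R)-4-benzyl-2-oxo-1,3-oxazolidin-3-yl]-4-oxobutanoate | COC(=O)CCC(=O)N1[C@H](Cc2ccccc2)COC1=O | intermediate
4 | 3,4-dimethoxybenzaldehyde | COc1ccc(C=O)cc1OC | starting material
5 | methyl (3R,4R)-3-{[(4R)-4-benzyl-2-oxo-1,3-oxazolidin-3-yl]carbonyl}-4-(3,4-dimethoxyphenyl)-4-hydroxybutanoate (syn-aldol adduct) | COc1ccc([C@H](O)[C@@H](CC(=O)OC)C(=O)N2[C@H](Cc3ccccc3)COC2=O)cc1OC | intermediate (not isolated)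
6 | (4R)-4-benzyl-3-{[(2R,3R)-2-(3,4-dimethoxyphenyl)-5-oxooxolan-3-yl]carbonyl}-1,3-oxazolidin-2-one (trans lactone) | COc1ccc([C@@H]2OC(=O)C[C@H]2C(=O)N3[C@H](Cc4ccccc4)COC3=O)cc1OC | intermediate
7 | (2R,3R)-2-(3,4-dimethoxyphenyl)-5-oxooxolane-3-carboxylic acid | COc1ccc([C@@H]2OC(=O)C[C@H]2C(=O)O)cc1OC | intermediate
8 | (4S,5R)-5-(3,4-dimethoxyphenyl)-4-(hydroxymethyl)oxolan-2-one | COc1ccc([C@@H]2OC(=O)C[C@H]2CO)cc1OC | intermediate
9 | (4S,5R)-4-{[(tert-butyldimethylsilyl)oxy]methyl}-5-(3,4-dimethoxyphenyl)oxolan-2-one | COc1ccc([C@@H]2OC(=O)C[C@H]2CO[Si](C)(C)C(C)(C)C)cc1OC | intermediate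
10 | (2R,3S)-5-[(tert-butyldimethylsilyl)oxy]-3-{[(tert-butyldimethylsilyl)oxy]methyl}-2-(3,4-dimethoxyphenyl)-2,3-dihydrofuran (silyl ketene acetal of 9) | COc1ccc([C@@H]2OC(O[Si](C)(C)C(C)(C)C)=C[C@H]2CO[Si](C)(C)C(C)(C)C)cc1OC | intermediate
11 | methyl 2-oxo-2H-pyran-5-carboxylate | COC(=O)C1=COC(=O)C=C1 | starting material
12 | methyl 3,6-dibromo-2-oxo-3,6-dihydro-2H-pyran-5-carboxylate | COC(=O)C1=CC(Br)C(=O)OC1Br | intermediate (not isolated)
13 | methyl 3-bromo-2-oxo-2H-pyran-5-carboxylate | COC(=O)C1=COC(=O)C(Br)=C1 | intermediate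
14 | [4+2] adduct of 10 and 13: a 2-oxabicyclo[2.2.2]oct-7-en-3-one with bromine on the bridgehead next to the carbonyl, the methyl ester on the alkene, and the dihydrofuran fused across the two new sp3 carbons (C3a on the O-bearing bridgehead, silyl ketal carbon C7a on the brominated bridgehead) | O=C1OC2C(C(=O)OC)=CC1(Br)C3(O[Si](C)(C)C(C)(C)C)O[C@@H](c4ccc(OC)c(OC)c4)[C@H](CO[Si](C)(C)C(C)(C)C)C23 | intermediate (not isolated)
15 | methyl (2R,3S)-7-bromo-7a-[(tert-butyldimethylsilyl)oxy]-3-{[(tert-butyldimethylsilyl)oxy]methyl}-2-(3,4-dimethoxyphenyl)-2,3,3a,7a-tetrahydro-1-benzofuran-5-carboxylate | COC(=O)C1=CC2[C@@H](CO[Si](C)(C)C(C)(C)C)[C@H](c3ccc(OC)c(OC)c3)OC2(O[Si](C)(C)C(C)(C)C)C(Br)=C1 | intermediate (not isolated)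
16 | methyl (2R,3S)-7-bromo-3-{[(tert-butyldimethylsilyl)oxy]methyl}-2-(3,4-dimethoxyphenyl)-2,3-dihydro-1-benzofuran-5-carboxylate | COc1ccc([C@@H]2Oc3c(Br)cc(C(=O)OC)cc3[C@H]2CO[Si](C)(C)C(C)(C)C)cc1OC | intermediate
17 | methyl (2R,3S)-3-{[(tert-butyldimethylsilyl)oxy]methyl}-2-(3,4-dimethoxyphenyl)-7-methoxy-2,3-dihydro-1-benzofuran-5-carboxylate | COc1ccc([C@@H]2Oc3c(OC)cc(C(=O)OC)cc3[C@H]2CO[Si](C)(C)C(C)(C)C)cc1OC | intermediate
18 | [(2R,3S)-3-{[(tert-butyldimethylsilyl)oxy]methyl}-2-(3,4-dimethoxyphenyl)-7-methoxy-2,3-dihydro-1-benzofuran-5-yl]methanol | COc1ccc([C@@H]2Oc3c(OC)cc(CO)cc3[C@H]2CO[Si](C)(C)C(C)(C)C)cc1OC | intermediate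
19 | (2R,3S)-3-{[(tert-butyldimethylsilyl)oxy]methyl}-2-(3,4-dimethoxyphenyl)-7-methoxy-2,3-dihydro-1-benzofuran-5-carbaldehyde | COc1ccc([C@@H]2Oc3c(OC)cc(C=O)cc3[C@H]2CO[Si](C)(C)C(C)(C)C)cc1OC | intermediate
20 | (2E)-3-[(2R,3S)-3-{[(tert-butyldimethylsilyl)oxy]methyl}-2-(3,4-dimethoxyphenyl)-7-methoxy-2,3-dihydro-1-benzofuran-5-yl]prop-2-enal | COc1ccc([C@@H]2Oc3c(OC)cc(/C=C/C=O)cc3[C@H]2CO[Si](C)(C)C(C)(C)C)cc1OC | intermediate
21 | 4-O-methylbalanophonin, (2E)-3-[(2R,3S)-2-(3,4-dimethoxyphenyl)-3-(hydroxymethyl)-7-methoxy-2,3-dihydro-1-benzofuran-5-yl]prop-2-enal | COc1ccc([C@@H]2Oc3c(OC)cc(/C=C/C=O)cc3[C@H]2CO)cc1OC | target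

**Step count.** Total: 13 steps. Longest linear sequence: 12 steps (steps 1–6 and 8–13); step 7 is a one-step side branch.

**Steps most likely to fail**

Step 8. After ring A has formed, aromatisation may proceed by cleavage of the C7a–O1 bond, or the ketal silyl group may be lost before elimination, so that the dihydrofuran ring opens instead of silanol being expelled. The fallback closes the heterocycle by a different bond, C2–O1. It sets out from 15, made as in step 8 up to the loss of CO2 with the DBU treatment omitted. One equivalent of Bu4NF with AcOH in THF at −20 °C cleaves the ketal silyl group on purpose; the hemiketal collapses to the dienone, which tautomerises to the ring-opened phenol methyl 3-bromo-5-[(2S,3R)-1-[(tert-butyldimethylsilyl)oxy]-3-(3,4-dimethoxyphenyl)-3-hydroxypropan-2-yl]-4-hydroxybenzoate F1. BF3·OEt2 in CH2Cl2 at −40 °C should then ionise the veratryl carbinol, and the phenol oxygen captures the benzylic cation anti to the C3 substituent (acid-mediated cycloetherification, trans by both kinetic and thermodynamic preference; C3 is not involved). This returns the route to 16.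

Step 9. The C7–Br bond may be reduced to C–H through β-hydride elimination from the palladium methoxide, or C–O reductive elimination may stall at the position next to O1. The fallback installs oxygen through boron. It sets out from 16: Miyaura borylation (B2pin2, Pd(dppf)Cl2, KOAc, dioxane, 80 °C) should give the boronate methyl (2R,3S)-3-{[(tert-butyldimethylsilyl)oxy]methyl}-2-(3,4-dimethoxyphenyl)-7-(4,4,5,5-tetramethyl-1,3,2-dioxaborolan-2-yl)-2,3-dihydro-1-benzofuran-5-carboxylate F2. Oxidation with NaBO3·4H2O in THF/H2O at 25 °C gives the phenol methyl (2R,3S)-3-{[(tert-butyldimethylsilyl)oxy]methyl}-2-(3,4-dimethoxyphenyl)-7-hydroxy-2,3-dihydro-1-benzofuran-5-carboxylate F3, and O-methylation (MeI, K2CO3, acetone) returns the route to 17.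

Step 12. Olefination of the electron-rich aldehyde may be slow, and the product enal may be homologated further by the formylmethylene ylide. The fallback builds the enal at the ester oxidation level. It sets out from 19: Horner–Wadsworth–Emmons reaction with triethyl phosphonoacetate (NaH, THF, 0 °C) should give ethyl (2E)-3-[(2R,3S)-3-{[(tert-butyldimethylsilyl)oxy]methyl}-2-(3,4-dimethoxyphenyl)-7-methoxy-2,3-dihydro-1-benzofuran-5-yl]prop-2-enoate F4. DIBAL-H in CH2Cl2 at −78 °C gives the allylic alcohol (2E)-3-[(2R,3S)-3-{[(tert-butyldimethylsilyl)oxy]methyl}-2-(3,4-dimethoxyphenyl)-7-methoxy-2,3-dihydro-1-benzofuran-5-yl]prop-2-en-1-ol F5, and MnO2 in CH2Cl2 returns the route to 20.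

**Further compounds**

F1 | step 8 | methyl 3-bromo-5-[(2S,3R)-1-[(tert-butyldimethylsilyl)oxy]-3-(3,4-dimethoxyphenyl)-3-hydroxypropan-2-yl]-4-hydroxybenzoate | COC(=O)c1cc(Br)c(O)c(c1)[C@@H](CO[Si](C)(C)C(C)(C)C)[C@@H](O)c2ccc(OC)c(OC)c2
F2 | step 9 | methyl (2R,3S)-3-{[(tert-butyldimethylsilyl)oxy]methyl}-2-(3,4-dimethoxyphenyl)-7-(4,4,5,5-tetramethyl-1,3,2-dioxaborolan-2-yl)-2,3-dihydro-1-benzofuran-5-carboxylate | COc1ccc([C@@H]2Oc3c(B4OC(C)(C)C(C)(C)O4)cc(C(=O)OC)cc3[C@H]2CO[Si](C)(C)C(C)(C)C)cc1OC
F3 | step 9 | methyl (2R,3S)-3-{[(tert-butyldimethylsilyl)oxy]methyl}-2-(3,4-dimethoxyphenyl)-7-hydroxy-2,3-dihydro-1-benzofuran-5-carboxylate | COc1ccc([C@@H]2Oc3c(O)cc(C(=O)OC)cc3[C@H]2CO[Si](C)(C)C(C)(C)C)cc1OC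
F4 | step 12 | ethyl (2E)-3-[(2R,3S)-3-{[(tert-butyldimethylsilyl)oxy]methyl}-2-(3,4-dimethoxyphenyl)-7-methoxy-2,3-dihydro-1-benzofuran-5-yl]prop-2-enoate | COc1ccc([C@@H]2Oc3c(OC)cc(/C=C/C(=O)OCC)cc3[C@H]2CO[Si](C)(C)C(C)(C)C)cc1OC
F5 | step 12 | (2E)-3-[(2R,3S)-3-{[(tert-butyldimethylsilyl)oxy]methyl}-2-(3,4-dimethoxyphenyl)-7-methoxy-2,3-dihydro-1-benzofuran-5-yl]prop-2-en-1-ol | COc1ccc([C@@H]2Oc3c(OC)cc(/C=C/CO)cc3[C@H]2CO[Si](C)(C)C(C)(C)C)cc1OC
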